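**Strategy.** Everything rests on the C6'(sp2)–C7'(sp) bond between ring A (the acetoxytrimethylcyclohexene) and the alkyne. C6' is the carbonyl carbon of a 2,2,6-trimethylcyclohexanone that can enolise only toward C5', so its enol triflate fixes the ring alkene, and C7' is a terminal alkyne carbon. A Sonogashira coupling therefore unites the ring A triflate with the complete C28 polyenyne, which already carries butenolide ring B and epoxycyclohexanol ring C, and gives the target directly. The C28 alkyne is grown from a twofold-symmetric C14 tetraenediyne: one terminus builds ring B by tandem coupling–lactonisation, the other is reserved for the key step. Both six-membered rings derive from one actinol-derived enol triflate.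

Key step: step 16

Remark: positions are quoted in carotenoid numbering (ring C carries C1–C6 with the 5,6-epoxide, ring A carries C1'–C6'); (4R,6R)-actinol and (E)-3-methylpent-2-en-4-yn-1-ol are taken as purchasable industrial carotenoid intermediates.

**Route**

Step 1
Reactants: 1 (4R,6R)-4-hydroxy-2,2,6-trimethylcyclohexan-1-one (actinol)
Product: 2 (1R,5R)-3,3,5-trimethyl-4-oxocyclohexyl acetate
Conditions: Ac2O, pyridine, DMAP (cat.), CH2Cl2, 0 °C to rt
Reagents that add atoms: acetic anhydride CC(=O)OC(C)=O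
Why: DMAP-catalysed O-acylation of the unhindered secondary alcohol should be fast and leaves the ketone and the carbinol stereocentre (the future C3' of ring A and C3 of ring C) untouched.

Step 2
Reactants: 2 (1R,5R)-3,3,5-trimethyl-4-oxocyclohexyl acetate
Product: 3 (1R)-3,5,5-trimethyl-4-(trifluoromethylsulfonyloxy)cyclohex-3-en-1-yl acetate
Conditions: Tf2O, 2,6-di-tert-butyl-4-methylpyridine, CH2Cl2, 0 °C to rt
Reagents that add atoms: trifluoromethanesulfonic anhydride O=S(=O)(OS(=O)(=O)C(F)(F)F)C(F)(F)F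
Why: Enol triflate formation by O-triflation of the ketone and deprotonation with a hindered, non-nucleophilic pyridine; one α-carbon is quaternary, so a single tetrasubstituted enol triflate can form, the acetate is spared, and the methyl-bearing stereocentre is deliberately erased.

Step 3
Reactants: 3 (1R)-3,5,5-trimethyl-4-(trifluoromethylsulfonyloxy)cyclohex-3-en-1-yl acetate
Product: 4 (1R)-4-(hydroxymethyl)-3,5,5-trimethylcyclohex-3-en-1-yl acetate
Conditions: Bu3SnCH2OH, Pd(PPh3)4 (cat.), LiCl, 1,4-dioxane, 100 °C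
Reagents that add atoms: (tributylstannyl)methanol CCCC[Sn](CCCC)(CCCC)CO
Why: Stille coupling in which the hydroxymethyl group of the stannane is transferred to the alkenyl triflate, LiCl assisting triflate exchange at divalent palladium, with the acetate and the stereocentre unaffected.

Step 4
Reactants: 4 (1R)-4-(hydroxymethyl)-3,5,5-trimethylcyclohex-3-en-1-yl acetate
Product: 5 (1R,4S,6R)-1-(hydroxymethyl)-2,2,6-trimethyl-7-oxabicyclo[4.1.0]heptan-4-yl acetate
Conditions: Ti(OiPr)4 (cat.), D-(−)-diethyl tartrate (cat.), t-BuOOH, 4 Å MS, CH2Cl2, −20 °C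
Reagents that add atoms: tert-butyl hydroperoxide CC(C)(C)OO
Why: Katsuki–Sharpless asymmetric epoxidation of the titanium-bound allylic alkoxide, in which the D-(−)-tartrate ligand should deliver oxygen under reagent control to the alkene face anti to the acetoxy group and so set both epoxide carbons (C5 and C6 of ring C) at once.

Step 5
Reactants: 5 (1R,4S,6R)-1-(hydroxymethyl)-2,2,6-trimethyl-7-oxabicyclo[4.1.0]heptan-4-yl acetate
Product: 6 (1S,4S,6R)-1-formyl-2,2,6-trimethyl-7-oxabicyclo[4.1.0]heptan-4-yl acetate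
Conditions: Dess–Martin periodinane, pyridine, CH2Cl2, rt
Reagents that add atoms: none
Why: Dess–Martin oxidation of the primary alcohol under buffered conditions; the α-carbon is a quaternary epoxide carbon, so the aldehyde cannot epimerise, and epoxide and acetate should survive.

Step 6
Reactants: 6 (1S,4S,6R)-1-formyl-2,2,6-trimethyl-7-oxabicyclo[4.1.0]heptan-4-yl acetate
Product: 8 (1R,4S,6R)-1-ethynyl-2,2,6-trimethyl-7-oxabicyclo[4.1.0]heptan-4-ol, via acetoxy alkyne 7 (not isolated)
Conditions: MeC(O)C(N2)P(O)(OMe)2, K2CO3, MeOH, 0 °C to rt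
Reagents that add atoms: dimethyl (1-diazo-2-oxopropyl)phosphonate CC(=O)C(=[N+]=[N-])P(=O)(OC)OC
Why: Seyferth–Gilbert homologation in the Ohira–Bestmann variant converts the non-enolisable aldehyde into the terminal alkyne, and the same K2CO3/MeOH medium should then methanolyse the acetate, freeing the C3 hydroxyl without touching the tetrasubstituted epoxide.

Step 7
Reactants: 8 (1R,4S,6R)-1-ethynyl-2,2,6-trimethyl-7-oxabicyclo[4.1.0]heptan-4-ol
Product: 9 (1S,4S,6R)-2,2,6-trimethyl-1-[(E)-2-(tributylstannyl)ethenyl]-7-oxabicyclo[4.1.0]heptan-4-ol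
Conditions: Bu3SnH, PdCl2(PPh3)2 (cat.), THF, 0 °C
Reagents that add atoms: tributyltin hydride CCCC[SnH](CCCC)CCCC
Why: Palladium-catalysed syn-hydrostannation of the terminal alkyne should place tin on the terminal carbon, away from the quaternary epoxide carbon, and so give the (E)-alkenylstannane that becomes C7=C8.

Step 8
Reactants: 10 (2E)-3-methylpent-2-en-4-yn-1-ol
Product: 12 (2E)-3-methyl-5-(trimethylsilyl)pent-2-en-4-yn-1-ol, via bis-silyl ether 11 (not isolated)
Conditions: EtMgBr (2.2 equiv), THF, 0 °C to rt; Me3SiCl; then 1 M aq. H2SO4, rt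
Reagents that add atoms: chlorotrimethylsilane C[Si](C)(C)Cl
Why: Double deprotonation to the alkoxide–acetylide, silylation at both sites and acidic work-up, which cleaves only the labile O–Si bond, should give the C-silylated enynol with the E alkene unchanged.

Step 9
Reactants: 12 (2E)-3-methyl-5-(trimethylsilyl)pent-2-en-4-yn-1-ol
Product: 13 (2E)-3-methyl-5-(trimethylsilyl)pent-2-en-4-ynal
Conditions: MnO2, CH2Cl2, rt
Reagents that add atoms: none
Why: MnO2 oxidation is selective for the allylic alcohol and does not isomerise the trisubstituted E alkene.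

Step 10
Reactants: 13 (2E)-3-methyl-5-(trimethylsilyl)pent-2-en-4-ynal
Product: 14 [(3E,5E)-6-iodo-3-methylhexa-3,5-dien-1-yn-1-yl]trimethylsilane
Conditions: CrCl2, CHI3, THF/1,4-dioxane, 0 °C to rt
Reagents that add atoms: iodoform IC(I)I
Why: Takai olefination, in which the geminal dichromium species formed from iodoform and divalent chromium adds to the aldehyde and eliminates to give the (E)-alkenyl iodide.

Step 11
Reactants: 14 [(3E,5E)-6-iodo-3-methylhexa-3,5-dien-1-yn-1-yl]trimethylsilane (two molecules)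
Product: 16 (3E,5E,7E,9E)-3,10-dimethyl-1,12-bis(trimethylsilyl)dodeca-3,5,7,9-tetraene-1,11-diyne, via alkenylstannane 15 (not isolated)
Conditions: Me3SnSnMe3 (0.5 equiv), PdCl2(PPh3)2 (cat.), NMP, rt to 60 °C, dark
Reagents that add atoms: none
Why: One-pot stannylation–Stille homocoupling (Stille–Kelly type), in which half of the iodide is converted into the alkenylstannane and couples with the other half with retention at both alkenes, should give the symmetric all-E tetraene.

Step 12
Reactants: 16 (3E,5E,7E,9E)-3,10-dimethyl-1,12-bis(trimethylsilyl)dodeca-3,5,7,9-tetraene-1,11-diyne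
Product: 17 (3E,5E,7E,9E)-3,10-dimethyldodeca-3,5,7,9-tetraene-1,11-diyne
Conditions: K2CO3 (cat.), MeOH/THF, 0 °C to rt, dark
Reagents that add atoms: none
Why: Base-catalysed methanolysis of the two alkynyl C–Si bonds (protodesilylation) frees both terminal alkynes without touching the tetraene.

Step 13
Reactants: 18 propiolic acid
Product: 19 (2E)-2,3-dibromoprop-2-enoic acid
Conditions: Br2, CHCl3, 0 °C to rt
Reagents that add atoms: bromine BrBr
Why: Electrophilic anti-addition of bromine across the alkyne should give the E-dibromide, in which the β-bromine is cis to the carboxyl group as the later lactonisation requires.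

Step 14
Reactants: 17 (3E,5E,7E,9E)-3,10-dimethyldodeca-3,5,7,9-tetraene-1,11-diyne (4 equiv); 19 (2E)-2,3-dibromoprop-2-enoic acid
Product: 21 (5Z)-3-bromo-5-[(2E,4E,6E,8E)-2,9-dimethylundeca-2,4,6,8-tetraen-10-yn-1-ylidene]furan-2(5H)-one, via bromoenynoic acid 20 (not isolated)
Conditions: Pd(PPh3)4 (cat.), CuI (cat.), Et3N, MeCN, rt, dark
Reagents that add atoms: none
Why: Tandem Sonogashira coupling–lactonisation, in which zerovalent palladium inserts into the more electrophilic β-C–Br bond, the resulting enynoate closes 5-exo-dig by anti-addition of the carboxylate across the alkyne to give the (Z)-ylidenebutenolide (ring B), and the excess of the symmetric diyne should ensure that only one terminus reacts.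

Step 15
Reactants: 21 (5Z)-3-bromo-5-[(2E,4E,6E,8E)-2,9-dimethylundeca-2,4,6,8-tetraen-10-yn-1-ylidene]furan-2(5H)-one; 9 (1S,4S,6R)-2,2,6-trimethyl-1-[(E)-2-(tributylstannyl)ethenyl]-7-oxabicyclo[4.1.0]heptan-4-ol
Product: 22 (5Z)-5-[(2E,4E,6E,8E)-2,9-dimethylundeca-2,4,6,8-tetraen-10-yn-1-ylidene]-3-{(E)-2-[(1S,4S,6R)-4-hydroxy-2,2,6-trimethyl-7-oxabicyclo[4.1.0]heptan-1-yl]ethenyl}furan-2(5H)-one
Conditions: Pd2(dba)3 (cat.), AsPh3, NMP, rt to 40 °C, dark
Reagents that add atoms: none
Why: Stille coupling at the C3–Br bond of the butenolide with retention of the E geometry of the stannane, under neutral, base-free and copper-free conditions that should spare the terminal alkyne, the ylidenebutenolide, the epoxide and the free hydroxyl.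

Step 16
Reactants: 22 (5Z)-5-[(2E,4E,6E,8E)-2,9-dimethylundeca-2,4,6,8-tetraen-10-yn-1-ylidene]-3-{(E)-2-[(1S,4S,6R)-4-hydroxy-2,2,6-trimethyl-7-oxabicyclo[4.1.0]heptan-1-yl]ethenyl}furan-2(5H)-one; 3 (1R)-3,5,5-trimethyl-4-(trifluoromethylsulfonyloxy)cyclohex-3-en-1-yl acetate (1.5 equiv)
Product: 23 (1R)-4-[(3E,5E,7E,9E)-11-[(2Z)-4-{(E)-2-[(1S,4S,6R)-4-hydroxy-2,2,6-trimethyl-7-oxabicyclo[4.1.0]heptan-1-yl]ethenyl}-5-oxofuran-2(5H)-ylidene]-3,10-dimethylundeca-3,5,7,9-tetraen-1-yn-1-yl]-3,5,5-trimethylcyclohex-3-en-1-yl acetate (CNP0337675.1)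
Conditions: Pd(PPh3)4 (cat.), CuI (cat.), Et3N, DMF (degassed), rt to 40 °C, dark
Reagents that add atoms: none
Why: Zerovalent palladium inserts into the C6'–O bond of enol triflate 3, the terminal C7'–H of 22 is converted by CuI (monovalent copper) and Et3N into a copper acetylide, and transmetalation followed by reductive elimination forms the C6'(sp2)–C7'(sp) bond (Sonogashira coupling). The closest known reaction type is the Sonogashira coupling of hindered 2,6,6-trimethylcyclohexenyl triflates with terminal enynes. The step closes no ring and creates no stereocentre; the C3' centre of 3 and the three centres of ring C lie remote from the reacting atoms and should be carried through unchanged. The selectivity needed is chemoselectivity with retention of every alkene geometry: 22 has a single terminal alkyne and no carbon–halogen bond, and 3 has a single C–OTf bond whose position was fixed by the one enolisable α-carbon of ketone 2, so only one cross-coupling is possible. The amine base at or near room temperature should leave the acetate, the free hydroxyl, the epoxide and the (Z)-ylidenebutenolide untouched, and exclusion of oxygen suppresses oxidative dimerisation of the alkyne.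

**Compound list**

1 | (4R,6R)-4-hydroxy-2,2,6-trimethylcyclohexan-1-one (actinol) | O[C@@H]1C[C@@H](C)C(=O)C(C)(C)C1 | starting material
2 | (1R,5R)-3,3,5-trimethyl-4-oxocyclohexyl acetate | CC(=O)O[C@@H]1C[C@@H](C)C(=O)C(C)(C)C1 | intermediate
3 | (1R)-3,5,5-trimethyl-4-(trifluoromethylsulfonyloxy)cyclohex-3-en-1-yl acetate | CC(=O)O[C@@H]1CC(C)=C(OS(=O)(=O)C(F)(F)F)C(C)(C)C1 | intermediate
4 | (1R)-4-(hydroxymethyl)-3,5,5-trimethylcyclohex-3-en-1-yl acetate | CC(=O)O[C@@H]1CC(C)=C(CO)C(C)(C)C1 | intermediate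
5 | (1R,4S,6R)-1-(hydroxymethyl)-2,2,6-trimethyl-7-oxabicyclo[4.1.0]heptan-4-yl acetate (epoxide oxygen trans to the acetoxy group) | OC[C@@]12O[C@]1(C)C[C@@H](OC(C)=O)CC2(C)C | intermediate
6 | (1S,4S,6R)-1-formyl-2,2,6-trimethyl-7-oxabicyclo[4.1.0]heptan-4-yl acetate | O=C[C@@]12O[C@]1(C)C[C@@H](OC(C)=O)CC2(C)C | intermediate
7 | (1R,4S,6R)-1-ethynyl-2,2,6-trimethyl-7-oxabicyclo[4.1.0]heptan-4-yl acetate | C#C[C@@]12O[C@]1(C)C[C@@H](OC(C)=O)CC2(C)C | intermediate (not isolated)
8 | (1R,4S,6R)-1-ethynyl-2,2,6-trimethyl-7-oxabicyclo[4.1.0]heptan-4-ol | C#C[C@@]12O[C@]1(C)C[C@@H](O)CC2(C)C | intermediate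
9 | (1S,4S,6R)-2,2,6-trimethyl-1-[(E)-2-(tributylstannyl)ethenyl]-7-oxabicyclo[4.1.0]heptan-4-ol | CCCC[Sn](CCCC)(CCCC)/C=C/[C@@]12O[C@]1(C)C[C@@H](O)CC2(C)C | intermediate
10 | (2E)-3-methylpent-2-en-4-yn-1-ol | C#C/C(C)=C/CO | starting material
11 | trimethyl{[(2E)-3-methyl-5-(trimethylsilyl)pent-2-en-4-yn-1-yl]oxy}silane | C[Si](C)(C)C#C/C(C)=C/CO[Si](C)(C)C | intermediate (not isolated)
12 | (2E)-3-methyl-5-(trimethylsilyl)pent-2-en-4-yn-1-ol | C[Si](C)(C)C#C/C(C)=C/CO | intermediate
13 | (2E)-3-methyl-5-(trimethylsilyl)pent-2-en-4-ynal | C[Si](C)(C)C#C/C(C)=C/C=O | intermediate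
14 | [(3E,5E)-6-iodo-3-methylhexa-3,5-dien-1-yn-1-yl]trimethylsilane | C[Si](C)(C)C#C/C(C)=C/C=C/I | intermediate
15 | trimethyl[(3E,5E)-3-methyl-6-(trimethylstannyl)hexa-3,5-dien-1-yn-1-yl]silane | C[Si](C)(C)C#C/C(C)=C/C=C/[Sn](C)(C)C | intermediate (not isolated)
16 | (3E,5E,7E,9E)-3,10-dimethyl-1,12-bis(trimethylsilyl)dodeca-3,5,7,9-tetraene-1,11-diyne | C[Si](C)(C)C#C/C(C)=C/C=C/C=C/C=C(C)/C#C[Si](C)(C)C | intermediate
17 | (3E,5E,7E,9E)-3,10-dimethyldodeca-3,5,7,9-tetraene-1,11-diyne | C#C/C(C)=C/C=C/C=C/C=C(C)/C#C | intermediate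
18 | propiolic acid | C#CC(=O)O | starting material
19 | (2E)-2,3-dibromoprop-2-enoic acid | OC(=O)/C(Br)=C\Br | intermediate
20 | (2E,6E,8E,10E,12E)-2-bromo-6,13-dimethylpentadeca-2,6,8,10,12-pentaene-4,14-diynoic acid | C#C/C(C)=C/C=C/C=C/C=C(C)/C#C/C=C(/Br)C(=O)O | intermediate (not isolated)
21 | (5Z)-3-bromo-5-[(2E,4E,6E,8E)-2,9-dimethylundeca-2,4,6,8-tetraen-10-yn-1-ylidene]furan-2(5H)-one | C#C/C(C)=C/C=C/C=C/C=C(C)/C=C1C=C(Br)C(=O)O/1 | intermediate
22 | (5Z)-5-[(2E,4E,6E,8E)-2,9-dimethylundeca-2,4,6,8-tetraen-10-yn-1-ylidene]-3-{(E)-2-[(1S,4S,6R)-4-hydroxy-2,2,6-trimethyl-7-oxabicyclo[4.1.0]heptan-1-yl]ethenyl}furan-2(5H)-one | C#C/C(C)=C/C=C/C=C/C=C(C)/C=C1C=C(/C=C/[C@@]23O[C@]2(C)C[C@@H](O)CC3(C)C)C(=O)O/1 | intermediate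
23 | (1R)-4-[(3E,5E,7E,9E)-11-[(2Z)-4-{(E)-2-[(1S,4S,6R)-4-hydroxy-2,2,6-trimethyl-7-oxabicyclo[4.1.0]heptan-1-yl]ethenyl}-5-oxofuran-2(5H)-ylidene]-3,10-dimethylundeca-3,5,7,9-tetraen-1-yn-1-yl]-3,5,5-trimethylcyclohex-3-en-1-yl acetate (CNP0337675.1) | CC(=O)O[C@@H]1CC(C)=C(C#C/C(C)=C/C=C/C=C/C=C(C)/C=C2C=C(/C=C/[C@@]34O[C@]3(C)C[C@@H](O)CC4(C)C)C(=O)O/2)C(C)(C)C1 | target

**Totals**

Total step count: 16.
Longest linear sequence: 9 steps (1 → 2 → 3 → 4 → 5 → 6 → 8 → 9 → 22 → 23, that is steps 1–7, 15 and 16).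

**Steps most likely to fail, with fallbacks**

Step 14. What may go wrong: the two ends of the symmetric diyne may not be differentiated cleanly, with double coupling or oligomer growth through the residual C3–Br bond. The carboxylate may also close 6-endo instead of 5-exo, or the enynoate may fail to cyclise under the coupling conditions. The fallback separates the C–C coupling from the C–O ring closure. It sets out from 19, which is esterified (MeOH, H2SO4) to methyl (2E)-2,3-dibromoprop-2-enoate F1. Sonogashira coupling of F1 with excess 17 (PdCl2(PPh3)2, CuI, Et3N, MeCN, rt), which should stop at the β-bromide of such esters, would give methyl (2E,6E,8E,10E,12E)-2-bromo-6,13-dimethylpentadeca-2,6,8,10,12-pentaene-4,14-diynoate F2. Saponification (LiOH, THF/H2O, 0 °C) would give acid 20, now isolated, and AgNO3 (cat.) in acetone should close it 5-exo-dig to 21, where the route is rejoined.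

Step 16. What may go wrong: oxidative dimerisation of the precious C28 alkyne at the copper stage, or slow oxidative addition into the hindered tetrasubstituted triflate while the polyene–butenolide isomerises or degrades in the amine medium. The fallback forms the same C6'–C7' bond earlier, on the robust diyne, and finishes with the Stille coupling. It sets out from 17 (4 equiv) and 3, whose Sonogashira coupling would give (1R)-4-[(3E,5E,7E,9E)-3,10-dimethyldodeca-3,5,7,9-tetraene-1,11-diyn-1-yl]-3,5,5-trimethylcyclohex-3-en-1-yl acetate F3. The tandem coupling–lactonisation of F3 with 19 would pass through (2E,6E,8E,10E,12E)-15-[(4R)-4-acetoxy-2,6,6-trimethylcyclohex-1-en-1-yl]-2-bromo-6,13-dimethylpentadeca-2,6,8,10,12-pentaene-4,14-diynoic acid F4, not isolated, to (1R)-4-[(3E,5E,7E,9E)-11-[(2Z)-4-bromo-5-oxofuran-2(5H)-ylidene]-3,10-dimethylundeca-3,5,7,9-tetraen-1-yn-1-yl]-3,5,5-trimethylcyclohex-3-en-1-yl acetate F5. Stille coupling of F5 with 9 (Pd2(dba)3, AsPh3, NMP) would then arrive at 23.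

Step 3. What may go wrong: slow transmetalation of the sp3 hydroxymethyl group onto the hindered tetrasubstituted alkenylpalladium, so that reduction or hydrolysis of the triflate takes over. The fallback introduces the carbon as carbon monoxide. It sets out from 3, and palladium-catalysed reductive carbonylation (CO 1 atm, Bu3SnH by slow addition, Pd(PPh3)4, THF, 50 °C) would give (1R)-4-formyl-3,5,5-trimethylcyclohex-3-en-1-yl acetate F6. Luche reduction (NaBH4, CeCl3·7H2O, MeOH, 0 °C), which should leave the acetate intact, returns to 4.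

**Further compounds**

F1 | step 14 | methyl (2E)-2,3-dibromoprop-2-enoate | COC(=O)/C(Br)=C\Br
F2 | step 14 | methyl (2E,6E,8E,10E,12E)-2-bromo-6,13-dimethylpentadeca-2,6,8,10,12-pentaene-4,14-diynoate | C#C/C(C)=C/C=C/C=C/C=C(C)/C#C/C=C(/Br)C(=O)OC
F3 | step 16 | (1R)-4-[(3E,5E,7E,9E)-3,10-dimethyldodeca-3,5,7,9-tetraene-1,11-diyn-1-yl]-3,5,5-trimethylcyclohex-3-en-1-yl acetate | CC(=O)O[C@@H]1CC(C)=C(C#C/C(C)=C/C=C/C=C/C=C(C)/C#C)C(C)(C)C1
F4 | step 16 | (2E,6E,8E,10E,12E)-15-[(4R)-4-acetoxy-2,6,6-trimethylcyclohex-1-en-1-yl]-2-bromo-6,13-dimethylpentadeca-2,6,8,10,12-pentaene-4,14-diynoic acid | CC(=O)O[C@@H]1CC(C)=C(C#C/C(C)=C/C=C/C=C/C=C(C)/C#C/C=C(/Br)C(=O)O)C(C)(C)C1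
F5 | step 16 | (1R)-4-[(3E,5E,7E,9E)-11-[(2Z)-4-bromo-5-oxofuran-2(5H)-ylidene]-3,10-dimethylundeca-3,5,7,9-tetraen-1-yn-1-yl]-3,5,5-trimethylcyclohex-3-en-1-yl acetate | CC(=O)O[C@@H]1CC(C)=C(C#C/C(C)=C/C=C/C=C/C=C(C)/C=C2C=C(Br)C(=O)O/2)C(C)(C)C1
F6 | step 3 | (1R)-4-formyl-3,5,5-trimethylcyclohex-3-en-1-yl acetate | CC(=O)O[C@@H]1CC(C)=C(C=O)C(C)(C)C1
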